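A pitfall with a warm flask is to read its early lead as a better end.

| flask | starting material | protic impurity | catalyst | temperature | remark | time |
|---|---|---|---|---|---|---|
| Thursday's | 1 M | 0.040 M | 20 mM | 45 °C | run made earlier |  |
| Wednesday's | 1 M | 0.040 M | 20 mM | 70 °C | run made earlier |  |
| dusk | 2.0 M | 0.0400 M | 20 mM | 90 °C |  | 6.0 h |
| noon | 2.0 M | 0.0400 M | 20 mM | 70 °C |  | 6.0 h |
| winter | 2.0 M | 0.0400 M | 20 mM | 50 °C |  | 6.0 h |

- Thursday's (time / h: target / %, starting material / %): 2.50: 14.5, 69.3; 6.00: 31.9, 43.4; 12.0: 50.9, 20.8; 20.0: 61.2, 9.5; 30.0: 65.2, 5.8; 40.0: 68.2, 5.6; 50.0: 67.9, 5.0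
- Wednesday's (time / h: target / %, starting material / %): 0.667: 25.0, 57.5; 2.00: 51.7, 26.3; 4.00: 60.4, 15.1; 5.00: 61.9, 14.1; 8.00: 63.4, 13.8; 10.0: 63.0, 12.8; 15.0: 63.8, 13.9

(readings scatter by 0.5 percentage points)

- which flask leads in amount of target, in percent of the starting material charged ("all alike" within 1.5 percentage points) (dusk / noon / winter / all alike)
- how much target is there at the end, in percent of the starting material charged: dusk
- how much target is there at the end, in percent of the starting material charged: noon
- how much target is there at the end, in percent of the starting material charged: winter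

- the numbers in the tables scatter by 0.5 percentage points (one standard deviation)

Wednesday's flask at 70 °C held 60.4% target after 4.00 h, more than Thursday's flask at 45 °C held after 6.00 h. Yet the last readings were 67.9% for Thursday's and 63.8% for Wednesday's, so the cooler flask lagged and finished higher. The two fit once clock and plateau are kept apart.

I read the clock from the fall of starting material towards its last reading, which gave a rate λ of 0.151 h⁻¹ on Thursday's run and 1.02 h⁻¹ on Wednesday's. I took ln λ as straight in temperature, and I assumed that percentages carry from 1 M to 2.0 M, which no run tested. The shift factor s is the number of Thursday's hours that one hour at another temperature is worth. For winter, s = 1.47, so its 6.0 h count as 8.79 h. A straight line between Thursday's readings at 6.00 h and 12.0 h then gives 40.7%, which is low if anything, since the target rose more slowly over that stretch than over the one before it. Noon matches Wednesday's temperature, whose readings at 5.00 h and 8.00 h, either side of noon's 6.0 h, are 61.9% and 63.4%, both more than my figure for winter. Dusk's clock runs 4.61 times Wednesday's, so I took dusk to be on its plateau; since Wednesday's last reading stood lower than Thursday's, I expected that plateau lower still, and noon in the lead.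

The forecast named noon, with 56% for dusk, 62.7% for noon and 43% for winter, noting that starting material “relaxes cleanly to a plateau”.

The flasks gave 56.9% for dusk, 64.2% for noon and 43.8% for winter, so noon led, and winter stood 3.1 percentage points above my line.

    starting material + protic impurity → quenched substrate (k = 2.00 × 10⁻⁴ M⁻¹ s⁻¹, Ea = 89.0 kJ mol⁻¹)
    starting material + catalyst ⇌ target + catalyst, rate k2*[starting material]*[catalyst] forward; the back reaction follows from the equilibrium constant (K = 11.0, k = 0.00120 M⁻¹ s⁻¹, Ea = 60.0 kJ mol⁻¹, ΔH = −39.0 kJ mol⁻¹)
    isomer of the product ⇌ starting material (k = 8.30 × 10⁻⁶ s⁻¹, Ea = 111 kJ mol⁻¹)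
    target ⇌ isomer of the product (K = 0.350, k = 3.20 × 10⁻⁵ s⁻¹, Ea = 100 kJ mol⁻¹, ΔH = −6.00 kJ mol⁻¹)
    (constants at 50 °C)

Noon passed 50 percent conversion at 0.922 h, well inside its 6.0 h, whereas winter's exchange between isomer of the product and starting material has a relaxation half-life of 4.78 h, both ways together, against the same 6.0 h, and winter reaches 68.0% target at 60.0 h. Winter left until 15 h counts 22.1 h on Thursday's clock, where a straight line between Thursday's readings at 20.0 h and 30.0 h gives 62.0%; that flask gave 64.2%.

(The runs come from a simulation with made-up constants; the scatter is artificial.)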